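The pyranone ring is disconnected at O1–C8a. The oxygens at C5 and C8 of ring A stand para to each other, so this ring can travel at the quinone oxidation level. There C8a is still a CH carbon and lies beta to both the C5 quinone carbonyl and the C4 ketone. In one operation the enol oxygen of a pendant 1,3-diketone adds to C8a and the adduct aromatises. This closes ring C and should deliver a 5,8-dihydroxychromone with the 5-OH chelated and the 8-OH free for methylation. The precursor is a 2-acyl-5-methoxy-1,4-benzoquinone whose acyl chain is a 2-benzyloxy-1,3-diketone ending in benzyl-protected ring B.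

Key step: step 6

Assumption: the aryl bromide, the Weinreb amide and the 4-O-methylgallic acid used below are taken as catalogue compounds.
Assumption: the benzyloxy-bearing carbon of the open-chain diketone and of the quinone is a labile stereocentre; both are handled as racemates, and the centre becomes sp2 in the key step, so the achiral target needs no stereocontrol.

Step 1
Reactants: 1 1-bromo-2,4,5-trimethoxybenzene; 2 2-(benzyloxy)-N-methoxy-N-methylacetamide
Product: 4 2-(benzyloxy)-1-(2,4,5-trimethoxyphenyl)ethan-1-one, via 2,4,5-trimethoxyphenyllithium 3 (not isolated)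
Conditions: n-BuLi (1.05 equiv), THF, −78 °C, 20 min; then 2, −78 to 0 °C; aq. NH4Cl
Reagents that add atoms: none
Why: Bromine–lithium exchange at −78 °C should give the aryllithium cleanly, and its single addition to the Weinreb amide (Weinreb ketone synthesis) should release the ketone on work-up, with no Lewis acid present that could cleave the benzyl ether.

Step 2
Reactants: 5 3,5-dihydroxy-4-methoxybenzoic acid
Product: 7 3,5-bis(benzyloxy)-4-methoxybenzoic acid, via benzyl 3,5-bis(benzyloxy)-4-methoxybenzoate 6 (not isolated)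
Conditions: BnBr (3.3 equiv), K2CO3, DMF, 60 °C; then NaOH, MeOH/H2O, 70 °C; aq. HCl
Reagents that add atoms: benzyl bromide, BrCc1ccccc1; sodium hydroxide, [Na+].[OH-]
Why: Williamson etherification should benzylate both phenols and the carboxylate, and saponification of the benzyl ester in the same flask should return the free acid with the aryl benzyl ethers untouched.

Step 3
Reactants: 7 3,5-bis(benzyloxy)-4-methoxybenzoic acid
Product: 8 3,5-bis(benzyloxy)-4-methoxybenzoyl chloride
Conditions: (COCl)2 (1.5 equiv), DMF (cat.), CH2Cl2, 0 °C to rt; concentrate, use crude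
Reagents that add atoms: oxalyl chloride, O=C(Cl)C(=O)Cl
Why: Acid chloride formation through the Vilsmeier-type chloroiminium species should be clean under these mild conditions, which leave benzyl and methyl ethers intact.

Step 4
Reactants: 4 2-(benzyloxy)-1-(2,4,5-trimethoxyphenyl)ethan-1-one; 8 3,5-bis(benzyloxy)-4-methoxybenzoyl chloride
Product: 10 2-(benzyloxy)-1-[3,5-bis(benzyloxy)-4-methoxyphenyl]-3-(2,4,5-trimethoxyphenyl)propane-1,3-dione (racemic), via lithium (Z)-2-(benzyloxy)-1-(2,4,5-trimethoxyphenyl)ethen-1-olate 9 (not isolated)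
Conditions: LiN(SiMe3)2 (2.2 equiv), THF, −78 °C, 45 min; then 8 (1.0 equiv), −78 to −20 °C; aq. NH4Cl
Reagents that add atoms: none
Why: C-acylation of the chelated lithium enolate by the aroyl chloride (crossed Claisen-type enolate acylation) should give the 1,3-diketone, the second equivalent of base converting it at once into its enolate and so shielding it from a second acylation.

Step 5
Reactants: 10 2-(benzyloxy)-1-[3,5-bis(benzyloxy)-4-methoxyphenyl]-3-(2,4,5-trimethoxyphenyl)propane-1,3-dione
Product: 11 2-{2-(benzyloxy)-3-[3,5-bis(benzyloxy)-4-methoxyphenyl]-3-oxopropanoyl}-5-methoxy-1,4-benzoquinone (racemic)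
Conditions: (NH4)2Ce(NO3)6 (2.2 equiv), MeCN/H2O (4:1), 0 °C, 10 min; cold extraction, crude used at once
Reagents that add atoms: water, O
Why: Oxidative demethylation by tetravalent cerium should turn the para-related 2- and 5-methoxy groups of the 2,4,5-trimethoxyphenyl ring into the quinone carbonyls, their oxygens coming from water, because this ring is by far the most electron-rich site, whereas the 1,2,3-trioxygenated benzoyl ring B and the diketone resting in its keto form should be oxidised much more slowly.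

Step 6
Reactants: 11 2-{2-(benzyloxy)-3-[3,5-bis(benzyloxy)-4-methoxyphenyl]-3-oxopropanoyl}-5-methoxy-1,4-benzoquinone
Product: 12 3-(benzyloxy)-2-[3,5-bis(benzyloxy)-4-methoxyphenyl]-5,8-dihydroxy-7-methoxy-4H-chromen-4-one
Conditions: NaOAc (0.2 equiv), AcOH/CH2Cl2 (1:9, degassed, 0.01 M), rt, Ar
Reagents that add atoms: none
Why: Proposed new method: acetate-mediated enolisation of the diketone toward the ring B carbonyl should expose an enol oxygen on the future C2 that adds to C8a, the unsubstituted quinone carbon lying beta to both the C5 quinone carbonyl and the C4 ketone, after which proton shifts convert the adduct into the aromatic 5,8-hydroquinone and make the closure irreversible. The closest known reaction type is the conjugate addition of heteroatom and enol nucleophiles to C3 of 2-acyl-1,4-benzoquinones with tautomerisation to the acylhydroquinone, here run intramolecularly with a diketone enol oxygen. Ring C is closed in a 6-endo-trig mode by the new O1–C8a bond. No stereocentre is formed, and the labile benzyloxy-bearing centre of 11 ends as the sp2 carbon C3. The step needs oxygen rather than carbon attack and C8a rather than C6 or C7 as acceptor: attack by the central carbon would give a four-membered ring, the tether cannot reach C6 or C7, and the C7 methoxy group turns the second enone of the quinone into a less electrophilic vinylogous ester. The buffered, dilute and oxygen-free medium is chosen to keep redox exchange between 12 and unreacted 11, and intermolecular additions, slow relative to the unimolecular closure.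

Step 7
Reactants: 12 3-(benzyloxy)-2-[3,5-bis(benzyloxy)-4-methoxyphenyl]-5,8-dihydroxy-7-methoxy-4H-chromen-4-one
Product: 13 3-(benzyloxy)-2-[3,5-bis(benzyloxy)-4-methoxyphenyl]-5-hydroxy-7,8-dimethoxy-4H-chromen-4-one
Conditions: MeI (1.2 equiv), K2CO3 (1.1 equiv), acetone (degassed), 40 °C, Ar
Reagents that add atoms: iodomethane, CI
Why: Williamson methylation should take place only at the 8-OH, since the 5-OH is tied up in a hydrogen bond to the C4 carbonyl and is far less acidic and nucleophilic, while exclusion of air guards the hydroquinone against autoxidation.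

Step 8
Reactants: 13 3-(benzyloxy)-2-[3,5-bis(benzyloxy)-4-methoxyphenyl]-5-hydroxy-7,8-dimethoxy-4H-chromen-4-one
Product: 14 3,5-dihydroxy-2-(3,5-dihydroxy-4-methoxyphenyl)-7,8-dimethoxy-4H-chromen-4-one
Conditions: H2 (1 atm), Pd/C (10 %), EtOAc/MeOH, rt
Reagents that add atoms: none
Why: Catalytic hydrogenolysis should cleave the three benzyl ethers (at O3 and on ring B) while the methyl ethers and the tetrasubstituted C2=C3 bond of the chromone stay untouched.

Compound list
1 | 1-bromo-2,4,5-trimethoxybenzene | COc1cc(OC)c(OC)cc1Br | starting material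
2 | 2-(benzyloxy)-N-methoxy-N-methylacetamide | CON(C)C(=O)COCc1ccccc1 | starting material
3 | 2,4,5-trimethoxyphenyllithium | [Li]c1cc(OC)c(OC)cc1OC | intermediate
4 | 2-(benzyloxy)-1-(2,4,5-trimethoxyphenyl)ethan-1-one | O=C(COCc1ccccc1)c1cc(OC)c(OC)cc1OC | intermediate
5 | 3,5-dihydroxy-4-methoxybenzoic acid | OC(=O)c1cc(O)c(OC)c(O)c1 | starting material
6 | benzyl 3,5-bis(benzyloxy)-4-methoxybenzoate | COc1c(OCc2ccccc2)cc(cc1OCc1ccccc1)C(=O)OCc1ccccc1 | intermediate
7 | 3,5-bis(benzyloxy)-4-methoxybenzoic acid | COc1c(OCc2ccccc2)cc(cc1OCc1ccccc1)C(=O)O | intermediate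
8 | 3,5-bis(benzyloxy)-4-methoxybenzoyl chloride | COc1c(OCc2ccccc2)cc(cc1OCc1ccccc1)C(=O)Cl | intermediate
9 | lithium (Z)-2-(benzyloxy)-1-(2,4,5-trimethoxyphenyl)ethen-1-olate | [Li]O/C(=C\OCc1ccccc1)c1cc(OC)c(OC)cc1OC | intermediate
10 | 2-(benzyloxy)-1-[3,5-bis(benzyloxy)-4-methoxyphenyl]-3-(2,4,5-trimethoxyphenyl)propane-1,3-dione (racemic, labile centre) | COc1c(OCc2ccccc2)cc(cc1OCc1ccccc1)C(=O)C(OCc1ccccc1)C(=O)c1cc(OC)c(OC)cc1OC | intermediate
11 | 2-{2-(benzyloxy)-3-[3,5-bis(benzyloxy)-4-methoxyphenyl]-3-oxopropanoyl}-5-methoxy-1,4-benzoquinone (racemic, labile centre) | COC1=CC(=O)C(C(=O)C(OCc2ccccc2)C(=O)c2cc(OCc3ccccc3)c(OC)c(OCc3ccccc3)c2)=CC1=O | intermediate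
12 | 3-(benzyloxy)-2-[3,5-bis(benzyloxy)-4-methoxyphenyl]-5,8-dihydroxy-7-methoxy-4H-chromen-4-one | COc1cc(O)c2c(=O)c(OCc3ccccc3)c(-c3cc(OCc4ccccc4)c(OC)c(OCc4ccccc4)c3)oc2c1O | intermediate
13 | 3-(benzyloxy)-2-[3,5-bis(benzyloxy)-4-methoxyphenyl]-5-hydroxy-7,8-dimethoxy-4H-chromen-4-one | COc1cc(O)c2c(=O)c(OCc3ccccc3)c(-c3cc(OCc4ccccc4)c(OC)c(OCc4ccccc4)c3)oc2c1OC | intermediate
14 | 3,5-dihydroxy-2-(3,5-dihydroxy-4-methoxyphenyl)-7,8-dimethoxy-4H-chromen-4-one | COc1cc(O)c2c(=O)c(O)c(-c3cc(O)c(OC)c(O)c3)oc2c1OC | target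

Total step count: 8. Longest linear sequence: 7 steps (steps 2 to 8, from compound 5).

Steps most likely to fail

Step 6 (proposed new method). The enol may add too slowly, so that redox exchange between the hydroquinone being formed and unreacted acylquinone, or intermolecular addition to the quinone, consumes the material. The fallback uses known chemistry only, sets out from acid chloride 8 and comes back to the route at 12. Hoesch acylation of phloroglucinol with benzyloxyacetonitrile (ZnCl2, HCl, Et2O; then aqueous hydrolysis) would give 2-(benzyloxy)-1-(2,4,6-trihydroxyphenyl)ethan-1-one F1. Its polyanion (excess LiN(SiMe3)2, THF, −78 °C) would be C-aroylated by 8 to 2-(benzyloxy)-1-[3,5-bis(benzyloxy)-4-methoxyphenyl]-3-(2,4,6-trihydroxyphenyl)propane-1,3-dione F2. Warming F2 in AcOH with a trace of H2SO4 would cyclodehydrate it to 3-(benzyloxy)-2-[3,5-bis(benzyloxy)-4-methoxyphenyl]-5,7-dihydroxy-4H-chromen-4-one F3; the two ortho hydroxyls are equivalent, so only one chromone can form. One equivalent of MeI with K2CO3 would methylate the non-chelated 7-OH to 3-(benzyloxy)-2-[3,5-bis(benzyloxy)-4-methoxyphenyl]-5-hydroxy-7-methoxy-4H-chromen-4-one F4. Elbs persulfate oxidation (K2S2O8, aq. KOH/pyridine) would place a sulfate para to the 5-oxygen, giving potassium 3-(benzyloxy)-2-[3,5-bis(benzyloxy)-4-methoxyphenyl]-5-hydroxy-7-methoxy-4-oxo-4H-chromen-8-yl sulfate F5, and warm dilute HCl would hydrolyse it to 12.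

Step 5. Tetravalent cerium may oxidise the enolisable diketone by single-electron transfer, or the ring may close in the acidic oxidising medium and the new hydroquinone be oxidised further. The fallback sets out from ketone 4 and comes back at 11; it moves the oxidative demethylation to a stage without the diketone and regenerates the quinone at the end under neutral conditions. (NH4)2Ce(NO3)6 in MeCN/H2O would turn 4 into 2-[(benzyloxy)acetyl]-5-methoxy-1,4-benzoquinone F6, and Na2S2O4 would reduce it to 2-(benzyloxy)-1-(2,5-dihydroxy-4-methoxyphenyl)ethan-1-one F7. t-BuMe2SiOTf with 2,6-lutidine would give 2-(benzyloxy)-1-{2,5-bis[(tert-butyldimethylsilyl)oxy]-4-methoxyphenyl}ethan-1-one F8. Enolate acylation with 8 under the conditions of step 4 would give 2-(benzyloxy)-1-[3,5-bis(benzyloxy)-4-methoxyphenyl]-3-{2,5-bis[(tert-butyldimethylsilyl)oxy]-4-methoxyphenyl}propane-1,3-dione F9. Bu4NF buffered with AcOH would free 2-(benzyloxy)-1-[3,5-bis(benzyloxy)-4-methoxyphenyl]-3-(2,5-dihydroxy-4-methoxyphenyl)propane-1,3-dione F10, and Ag2O (MgSO4, CH2Cl2) would oxidise this hydroquinone to 11.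

Step 4. The enolate may be acylated on oxygen instead of carbon, or the product enolate may be acylated a second time. The fallback sets out from 8 (with 4) and comes back at 10, replacing the acylation by an aldol addition and an oxidation. Reduction of 8 with LiAlH(O-t-Bu)3 at −78 °C would give 3,5-bis(benzyloxy)-4-methoxybenzaldehyde F11. Addition of enolate 9 to it would give 2-(benzyloxy)-3-[3,5-bis(benzyloxy)-4-methoxyphenyl]-3-hydroxy-1-(2,4,5-trimethoxyphenyl)propan-1-one F12 as a mixture of diastereomers. Dess–Martin oxidation would then give 10, which removes the carbinol centre and makes the diastereomer ratio irrelevant.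

Further compounds
F1 | step 6 | 2-(benzyloxy)-1-(2,4,6-trihydroxyphenyl)ethan-1-one | O=C(COCc1ccccc1)c1c(O)cc(O)cc1O
F2 | step 6 | 2-(benzyloxy)-1-[3,5-bis(benzyloxy)-4-methoxyphenyl]-3-(2,4,6-trihydroxyphenyl)propane-1,3-dione (racemic) | COc1c(OCc2ccccc2)cc(cc1OCc1ccccc1)C(=O)C(OCc1ccccc1)C(=O)c1c(O)cc(O)cc1O
F3 | step 6 | 3-(benzyloxy)-2-[3,5-bis(benzyloxy)-4-methoxyphenyl]-5,7-dihydroxy-4H-chromen-4-one | COc1c(OCc2ccccc2)cc(cc1OCc1ccccc1)-c1oc2cc(O)cc(O)c2c(=O)c1OCc1ccccc1
F4 | step 6 | 3-(benzyloxy)-2-[3,5-bis(benzyloxy)-4-methoxyphenyl]-5-hydroxy-7-methoxy-4H-chromen-4-one | COc1cc(O)c2c(=O)c(OCc3ccccc3)c(-c3cc(OCc4ccccc4)c(OC)c(OCc4ccccc4)c3)oc2c1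
F5 | step 6 | potassium 3-(benzyloxy)-2-[3,5-bis(benzyloxy)-4-methoxyphenyl]-5-hydroxy-7-methoxy-4-oxo-4H-chromen-8-yl sulfate | COc1cc(O)c2c(=O)c(OCc3ccccc3)c(-c3cc(OCc4ccccc4)c(OC)c(OCc4ccccc4)c3)oc2c1OS(=O)(=O)[O-].[K+]
F6 | step 5 | 2-[(benzyloxy)acetyl]-5-methoxy-1,4-benzoquinone | COC1=CC(=O)C(C(=O)COCc2ccccc2)=CC1=O
F7 | step 5 | 2-(benzyloxy)-1-(2,5-dihydroxy-4-methoxyphenyl)ethan-1-one | COc1cc(O)c(cc1O)C(=O)COCc1ccccc1
F8 | step 5 | 2-(benzyloxy)-1-{2,5-bis[(tert-butyldimethylsilyl)oxy]-4-methoxyphenyl}ethan-1-one | COc1cc(O[Si](C)(C)C(C)(C)C)c(cc1O[Si](C)(C)C(C)(C)C)C(=O)COCc1ccccc1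
F9 | step 5 | 2-(benzyloxy)-1-[3,5-bis(benzyloxy)-4-methoxyphenyl]-3-{2,5-bis[(tert-butyldimethylsilyl)oxy]-4-methoxyphenyl}propane-1,3-dione (racemic) | COc1cc(O[Si](C)(C)C(C)(C)C)c(cc1O[Si](C)(C)C(C)(C)C)C(=O)C(OCc1ccccc1)C(=O)c1cc(OCc2ccccc2)c(OC)c(OCc2ccccc2)c1
F10 | step 5 | 2-(benzyloxy)-1-[3,5-bis(benzyloxy)-4-methoxyphenyl]-3-(2,5-dihydroxy-4-methoxyphenyl)propane-1,3-dione (racemic) | COc1cc(O)c(cc1O)C(=O)C(OCc1ccccc1)C(=O)c1cc(OCc2ccccc2)c(OC)c(OCc2ccccc2)c1
F11 | step 4 | 3,5-bis(benzyloxy)-4-methoxybenzaldehyde | COc1c(OCc2ccccc2)cc(C=O)cc1OCc1ccccc1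
F12 | step 4 | 2-(benzyloxy)-3-[3,5-bis(benzyloxy)-4-methoxyphenyl]-3-hydroxy-1-(2,4,5-trimethoxyphenyl)propan-1-one (racemic, both diastereomers) | COc1c(OCc2ccccc2)cc(cc1OCc1ccccc1)C(O)C(OCc1ccccc1)C(=O)c1cc(OC)c(OC)cc1OC
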